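## Structural features

The target is a 2,3,4-trisubstituted oxolane of the 7,9'-epoxylignan (olivil) type; ring atoms are called O1, C2, C3, C4, C5 here, C3a is the hydroxymethyl carbon and C7' the benzylic methylene (IUPAC name: (3R,4R,5R)-5-(3,4-dihydroxyphenyl)-3-[(3,4-dimethoxyphenyl)methyl]-4-(hydroxymethyl)oxolan-3-ol). C2 is a benzylic ether carbon carrying the catechol ring, C3 carries CH2OH, C4 is fully substituted (tertiary OH and 3,4-dimethoxybenzyl), and C5 is an unsubstituted CH2 bound to O1. The three stereocenters are contiguous, and aryl (C2), hydroxymethyl (C3) and hydroxyl (C4) all lie on one face, with the benzyl group on the other. The fragile elements are the free catechol (oxidation), the C2–O1 bond para to a donor oxygen (acid ionization or quinone-methide formation would epimerize C2), and the tertiary alcohol within a 1,3-diol. The real difficulty is the C2/C3 cis pair: it is the less stable arrangement, and it is lost through any C2 cation or any C3 carbanion α to a carbonyl. The quaternary carbinol C4 must then be set relative to that pair, and the whole triad as one enantiomer. A useful latent feature is that raising C5 to the carboxyl level turns the ring into a 4,5-cis-disubstituted γ-butyrolactone whose only enolizable carbon is C4.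

## Logic of the disconnections

14 to 13 to 12. Bonds cut: the two aryl O–S bonds (14 to 13) and the two O–Si bonds (13 to 12). The catechol travels as a bis-sulfonate because an electron-poor aryl group makes the formyl carbon of 2 a better acceptor in the key step and suppresses ionization of C2–O1 in the Lewis-acidic step. The oxygens on C3a and C4 travel as silyl ethers through the enolate and hydride steps. No skeletal simplification; the demand is deprotection that is neither strongly acidic nor hot and basic.

12 to 11 to 10. Change at C5: its two C–H bonds are exchanged for a carbonyl, so that the ring of 10 is a γ-lactone. In 10 the only enolizable position is C4, the carbon still to be built; C3 is β and is never α to a carbonyl. The gain is a nucleophilic C4 in a ring that already holds O1–C2 and O1–C5. The demand on the forward steps is reduction of C5 to CH2 without breaking either C–O1 bond.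

10 to 8 + 9. Bond cut: C4–C7'. An enolate alkylation is directed by the adjacent C3 substituent and the cis aryl group on the same face. The benzyl group must enter anti to both, which leaves the oxygen on C4 cis to C3a, as the target requires.

8 to 6. Bond cut: C4–O. Oxygen goes in before carbon. The opposite order would put the hydroxyl trans to C3a, so this order is a strategic requirement. The configuration created here is erased again in the next enolization.

6 to 2 + 5. Bonds cut: C2–C3 and O1–C5. This is the key disconnection: both ring-forming bonds, the ring itself and the C2/C3 cis pair go back to an aryl aldehyde and a four-carbon enal. The forward step must be cis-selective, face-selective, and chemoselective for the cross-annulation.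

5 to 4 to 3, and 2 to 1. Bonds cut: one O–Si bond and the C–H bonds of a primary allylic alcohol (5 from 3), and two aryl O–S bonds (2 from 1). These are routine adjustments of commercial materials.

## Other disconnections considered

Alternative 1: (the first that comes to mind) Cut O1–C2 last, and before it C4–O, C4–C7' and C3–C2. Forward: tandem conjugate addition of a lithiated aryl dithiane to a butenolide with trapping by 9, then enolate hydroxylation, gives lactone A1; reduction and unmasking give tetraol A2; acid closes the ring through the benzylic cation at C2. Ground for rejection: the closure is an SN1 process that needs the electron-rich aryl group and is expected to place the aryl group trans to the C3 substituent, giving the 2-epimer A3 instead of 14. C2 is never under control, and the dithiane detour adds steps.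

Alternative 2: Cut C2–C3 through a temporary oxetane. Forward: exo-selective Paternò–Büchi photocycloaddition of 2 to A4 (dearomatization) gives A5, whose aryl/ring relationship maps onto the 2,3-cis pair. Hydroboration, oxidation, methylenation, convex-face epoxidation and aryl cuprate opening would give A6 with C4 also correct. Ground for rejection: stereochemically very secure, but the heteroarene oxygen ends up bridging C3a and C5, so the ring oxygen must be transposed (acetal opening, masking of C3a, re-closure onto C5). The adduct is also racemic and needs a resolution. This costs about five more steps than the chosen plan, whose annulation forms O1–C5 directly.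

Alternative 3: Cut O1–C5 and C4–C7' with C4 as a ketone. Forward: an auxiliary-controlled syn-aldol (acyl carbon = C4) gives A7; conversion of the acyl group to a halomethyl ketone and intramolecular O-alkylation closes the cis-oxolan-4-one A8; a benzyl organocerium adds anti to the C3 substituent. Ground for rejection: short, but in A8 C3 is α to a ketone in the less stable cis arrangement and must survive ring closure and a basic organometallic reagent; epimerization there leads into the 2,3-trans series. It also needs a stoichiometric auxiliary. The chosen plan uses the same anti-selectivity in an enolate alkylation while C3 is never enolizable.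

Key step: step 4

Assumption: the enantiomer of the cis-aminoindanol-derived N-mesityl triazolium salt that favours 6 is used; the sense of induction for this substrate pair is unassigned.

## Route

Step 1
Reactants: 1 3,4-dihydroxybenzaldehyde
Product: 2 4-formyl-1,2-phenylene bis(4-methylbenzenesulfonate)
Conditions: TsCl (2.3 equiv), Et3N, DMAP (cat.), CH2Cl2, 0 °C to rt
Reagents that add atoms: 4-methylbenzenesulfonyl chloride, Cc1ccc(cc1)S(=O)(=O)Cl
Why: O-sulfonylation of both phenols; no stereocenter; the sulfonates make the ring electron-poor for steps 4 and 8.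

Step 2
Reactants: 3 (Z)-but-2-ene-1,4-diol
Product: 4 (Z)-4-[(tert-butyldiphenylsilyl)oxy]but-2-en-1-ol
Conditions: NaH (1.0 equiv), THF, 0 °C; then TBDPSCl (1.0 equiv), 0 °C to rt
Reagents that add atoms: tert-butyl(chloro)diphenylsilane, CC(C)(C)[Si](Cl)(c1ccccc1)c1ccccc1
Why: Monosilylation of a symmetric diol through its sparingly soluble monosodium alkoxide (O-silylation); the alkene geometry is untouched.

Step 3
Reactants: 4 (Z)-4-[(tert-butyldiphenylsilyl)oxy]but-2-en-1-ol
Product: 5 (E)-4-[(tert-butyldiphenylsilyl)oxy]but-2-enal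
Conditions: (C5H5NH)[CrO3Cl] (pyridinium chlorochromate), Celite, CH2Cl2, rt
Reagents that add atoms: none
Why: Chlorochromate oxidation of the primary allylic alcohol; the mildly acidic medium should isomerize the first-formed (Z)-enal to the more stable (E)-enal.

Step 4
Reactants: 2 4-formyl-1,2-phenylene bis(4-methylbenzenesulfonate); 5 (E)-4-[(tert-butyldiphenylsilyl)oxy]but-2-enal
Product: 6 (4R,5R)-5-[3,4-bis(tosyloxy)phenyl]-4-{[(tert-butyldiphenylsilyl)oxy]methyl}oxolan-2-one (aryl and silyloxymethyl cis)
Conditions: the appropriate enantiomer of the cis-aminoindanol-derived N-mesityl triazolium chloride (10 mol%), DBU (15 mol%), 4 Å MS, THF, 25 °C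
Reagents that add atoms: none
Why: The free carbene adds to the formyl group of 5 and proton transfer gives the conjugated Breslow intermediate, a homoenolate equivalent whose β-carbon (C3) attacks the formyl carbon of 2 (C2–C3 bond); tautomerization to the acyl azolium is followed by attack of the new C2 alkoxide on the acyl carbon (O1–C5 bond), which releases the carbene. The closest known reaction type is the N-heterocyclic-carbene-catalysed homoenolate annulation of enals with aromatic aldehydes to γ-butyrolactones, a formal (3+2) cycloaddition. The one ring formed, the oxolan-2-one, closes by 5-exo-trig acylation of the alkoxide by the acyl azolium. The C2/C3 relative configuration is set in the C–C bond-forming transition state, for which this reaction class has an intrinsic preference for the cis lactone, attributed to hydrogen bonding between the enol O–H of the Breslow intermediate and the aldehyde oxygen, which holds the aryl group and the C3 substituent on the same side. The absolute configuration is imposed by the fused aminoindanol backbone, which shields one face of the homoenolate. The step needs selectivity for the cross-annulation over enal self-annulation and benzoin formation: 2 is non-enolizable and made more electrophilic by its sulfonate groups, and the N-mesityl group favours Breslow-intermediate formation from the enal. The silyloxy group on C3a is a poor leaving group, so elimination from the homoenolate should not compete, and the minor trans lactone would be removed by chromatography.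

Step 5
Reactants: 6 (4R,5R)-5-[3,4-bis(tosyloxy)phenyl]-4-{[(tert-butyldiphenylsilyl)oxy]methyl}oxolan-2-one
Product: 8 (3S,4R,5R)-5-[3,4-bis(tosyloxy)phenyl]-4-{[(tert-butyldiphenylsilyl)oxy]methyl}-3-[(triethylsilyl)oxy]oxolan-2-one (silyloxy trans to the C4 substituent), via potassium alkoxide 7 (not isolated)
Conditions: KN(SiMe3)2, THF, −78 °C; 2-(phenylsulfonyl)-3-phenyloxaziridine, −78 °C; then Et3SiCl, −78 to 0 °C
Reagents that add atoms: 2-(phenylsulfonyl)-3-phenyloxaziridine, O=S(=O)(c1ccccc1)N1OC1c1ccccc1; chlorotriethylsilane, CC[Si](Cl)(CC)CC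
Why: Enolate oxidation by an N-sulfonyloxaziridine: the potassium enolate at the lactone α-carbon is attacked on the face opposite the adjacent substituent and the aryl group, and the alkoxide is silylated in situ; this stereocenter is planarized again in step 6, so the step only has to put oxygen on that carbon.

Step 6
Reactants: 8 (3S,4R,5R)-5-[3,4-bis(tosyloxy)phenyl]-4-{[(tert-butyldiphenylsilyl)oxy]methyl}-3-[(triethylsilyl)oxy]oxolan-2-one; 9 4-(bromomethyl)-1,2-dimethoxybenzene
Product: 10 (3R,4R,5R)-5-[3,4-bis(tosyloxy)phenyl]-4-{[(tert-butyldiphenylsilyl)oxy]methyl}-3-[(3,4-dimethoxyphenyl)methyl]-3-[(triethylsilyl)oxy]oxolan-2-one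
Conditions: LiN(iPr)2, THF, −78 °C; then 9, DMPU, −78 to −30 °C
Reagents that add atoms: none
Why: Alkylation of the α-silyloxy lactone enolate with a benzylic bromide; the electrophile enters anti to the neighbouring silyloxymethyl group and the cis aryl group, so the benzyl group ends trans and the oxygen cis to the silyloxymethyl group, which sets the quaternary carbinol as in the target.

Step 7
Reactants: 10 (3R,4R,5R)-5-[3,4-bis(tosyloxy)phenyl]-4-{[(tert-butyldiphenylsilyl)oxy]methyl}-3-[(3,4-dimethoxyphenyl)methyl]-3-[(triethylsilyl)oxy]oxolan-2-one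
Product: 11 (3R,4R,5R)-5-[3,4-bis(tosyloxy)phenyl]-4-{[(tert-butyldiphenylsilyl)oxy]methyl}-3-[(3,4-dimethoxyphenyl)methyl]-3-[(triethylsilyl)oxy]oxolan-2-ol (mixture of anomers)
Conditions: iBu2AlH (1.2 equiv), CH2Cl2, −78 °C
Reagents that add atoms: none
Why: Partial reduction of the lactone stops at the tetrahedral aluminate at low temperature and gives the lactol; the aryl sulfonates and silyl ethers are inert, and the anomeric center disappears in step 8.

Step 8
Reactants: 11 (3R,4R,5R)-5-[3,4-bis(tosyloxy)phenyl]-4-{[(tert-butyldiphenylsilyl)oxy]methyl}-3-[(3,4-dimethoxyphenyl)methyl]-3-[(triethylsilyl)oxy]oxolan-2-ol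
Product: 12 (2R,3R,4R)-2-[3,4-bis(tosyloxy)phenyl]-3-{[(tert-butyldiphenylsilyl)oxy]methyl}-4-[(3,4-dimethoxyphenyl)methyl]-4-[(triethylsilyl)oxy]oxolane
Conditions: Et3SiH (3 equiv), BF3·OEt2 (2 equiv), CH2Cl2, −78 to −30 °C
Reagents that add atoms: none
Why: Ionic hydrogenation of the lactol (oxocarbenium ion at C5, hydride from the silane) turns C5 into CH2; the electron-poor aryl group disfavours ionization at the benzylic C2–O1 bond, so C2 should keep its configuration.

Step 9
Reactants: 12 (2R,3R,4R)-2-[3,4-bis(tosyloxy)phenyl]-3-{[(tert-butyldiphenylsilyl)oxy]methyl}-4-[(3,4-dimethoxyphenyl)methyl]-4-[(triethylsilyl)oxy]oxolane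
Product: 13 (3R,4R,5R)-5-[3,4-bis(tosyloxy)phenyl]-3-[(3,4-dimethoxyphenyl)methyl]-4-(hydroxymethyl)oxolan-3-ol
Conditions: HF·pyridine, pyridine/THF, 0 °C to rt
Reagents that add atoms: none
Why: Fluoride cleavage of both silyl ethers; aryl sulfonates and the benzylic ether are inert to buffered HF·pyridine.

Step 10
Reactants: 13 (3R,4R,5R)-5-[3,4-bis(tosyloxy)phenyl]-3-[(3,4-dimethoxyphenyl)methyl]-4-(hydroxymethyl)oxolan-3-ol
Product: 14 (3R,4R,5R)-5-(3,4-dihydroxyphenyl)-3-[(3,4-dimethoxyphenyl)methyl]-4-(hydroxymethyl)oxolan-3-ol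
Conditions: Mg turnings (excess), degassed MeOH, rt; aq. NH4Cl work-up under argon
Reagents that add atoms: none
Why: Reductive S–O cleavage of the aryl sulfonates by electron transfer from magnesium in methanol; the medium is only mildly basic at room temperature, so quinone-methide epimerization at C2 and oxidation of the catechol should be avoided.

## Compound list

1 | 3,4-dihydroxybenzaldehyde | O=Cc1ccc(O)c(O)c1 | starting material
2 | 4-formyl-1,2-phenylene bis(4-methylbenzenesulfonate) | O=Cc1ccc(OS(=O)(=O)c2ccc(C)cc2)c(OS(=O)(=O)c2ccc(C)cc2)c1 | intermediate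
3 | (Z)-but-2-ene-1,4-diol | OC/C=C\CO | starting material
4 | (Z)-4-[(tert-butyldiphenylsilyl)oxy]but-2-en-1-ol | OC/C=C\CO[Si](c1ccccc1)(c1ccccc1)C(C)(C)C | intermediate
5 | (E)-4-[(tert-butyldiphenylsilyl)oxy]but-2-enal | O=C/C=C/CO[Si](c1ccccc1)(c1ccccc1)C(C)(C)C | intermediate
6 | (4R,5R)-5-[3,4-bis(tosyloxy)phenyl]-4-{[(tert-butyldiphenylsilyl)oxy]methyl}oxolan-2-one | O=C1C[C@H](CO[Si](c2ccccc2)(c2ccccc2)C(C)(C)C)[C@H](c2ccc(OS(=O)(=O)c3ccc(C)cc3)c(OS(=O)(=O)c3ccc(C)cc3)c2)O1 | intermediate
7 | potassium (3S,4S,5R)-5-[3,4-bis(tosyloxy)phenyl]-4-{[(tert-butyldiphenylsilyl)oxy]methyl}-2-oxooxolan-3-olate | O=C1[C@@H]([O-])[C@H](CO[Si](c2ccccc2)(c2ccccc2)C(C)(C)C)[C@H](c2ccc(OS(=O)(=O)c3ccc(C)cc3)c(OS(=O)(=O)c3ccc(C)cc3)c2)O1.[K+] | intermediate (not isolated)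
8 | (3S,4R,5R)-5-[3,4-bis(tosyloxy)phenyl]-4-{[(tert-butyldiphenylsilyl)oxy]methyl}-3-[(triethylsilyl)oxy]oxolan-2-one | O=C1[C@@H](O[Si](CC)(CC)CC)[C@H](CO[Si](c2ccccc2)(c2ccccc2)C(C)(C)C)[C@H](c2ccc(OS(=O)(=O)c3ccc(C)cc3)c(OS(=O)(=O)c3ccc(C)cc3)c2)O1 | intermediate
9 | 4-(bromomethyl)-1,2-dimethoxybenzene | COc1ccc(CBr)cc1OC | starting material
10 | (3R,4R,5R)-5-[3,4-bis(tosyloxy)phenyl]-4-{[(tert-butyldiphenylsilyl)oxy]methyl}-3-[(3,4-dimethoxyphenyl)methyl]-3-[(triethylsilyl)oxy]oxolan-2-one | O=C1[C@@](O[Si](CC)(CC)CC)(Cc2ccc(OC)c(OC)c2)[C@H](CO[Si](c2ccccc2)(c2ccccc2)C(C)(C)C)[C@H](c2ccc(OS(=O)(=O)c3ccc(C)cc3)c(OS(=O)(=O)c3ccc(C)cc3)c2)O1 | intermediate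
11 | (3R,4R,5R)-5-[3,4-bis(tosyloxy)phenyl]-4-{[(tert-butyldiphenylsilyl)oxy]methyl}-3-[(3,4-dimethoxyphenyl)methyl]-3-[(triethylsilyl)oxy]oxolan-2-ol (anomers) | COc1ccc(C[C@]2(O[Si](CC)(CC)CC)C(O)O[C@@H](c3ccc(OS(=O)(=O)c4ccc(C)cc4)c(OS(=O)(=O)c4ccc(C)cc4)c3)[C@H]2CO[Si](c3ccccc3)(c3ccccc3)C(C)(C)C)cc1OC | intermediate
12 | (2R,3R,4R)-2-[3,4-bis(tosyloxy)phenyl]-3-{[(tert-butyldiphenylsilyl)oxy]methyl}-4-[(3,4-dimethoxyphenyl)methyl]-4-[(triethylsilyl)oxy]oxolane | COc1ccc(C[C@]2(O[Si](CC)(CC)CC)CO[C@@H](c3ccc(OS(=O)(=O)c4ccc(C)cc4)c(OS(=O)(=O)c4ccc(C)cc4)c3)[C@H]2CO[Si](c3ccccc3)(c3ccccc3)C(C)(C)C)cc1OC | intermediate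
13 | (3R,4R,5R)-5-[3,4-bis(tosyloxy)phenyl]-3-[(3,4-dimethoxyphenyl)methyl]-4-(hydroxymethyl)oxolan-3-ol | COc1ccc(C[C@]2(O)CO[C@@H](c3ccc(OS(=O)(=O)c4ccc(C)cc4)c(OS(=O)(=O)c4ccc(C)cc4)c3)[C@H]2CO)cc1OC | intermediate
14 | (3R,4R,5R)-5-(3,4-dihydroxyphenyl)-3-[(3,4-dimethoxyphenyl)methyl]-4-(hydroxymethyl)oxolan-3-ol | COc1ccc(C[C@]2(O)CO[C@@H](c3ccc(O)c(O)c3)[C@H]2CO)cc1OC | target

## Step count and risk

Total step count: 10. Longest linear sequence: 9 steps (3, 4, 5, 6, 8, 10, 11, 12, 13, 14); 8 steps from 1.

**Step 4 (key step).** The most likely failures are incomplete facial discrimination by the carbene (erosion of enantiomeric purity), a weak cis/trans preference, and diversion of the homoenolate into enal self-annulation. These are the known soft spots of homoenolate additions to simple aromatic aldehydes, and a γ-oxygenated alkyl enal is a less favourable partner than a cinnamaldehyde. The fallback sets out from 2 and returns at 8. It builds the cis pair by hydrogenation and secures the absolute configuration enzymatically. Iodine–magnesium exchange on the β-iodo enoate F1 (iPrMgCl·LiCl, THF, −40 °C; F1 comes from hydroiodination of the corresponding alkynoate) and addition to 2 should give, after lactonization of the alkoxide, butenolide F2. Hydrogenation over Rh/Al2O3 delivers hydrogen to the face away from the aryl group and gives the racemic cis-lactone F3. Enolate oxidation as in step 5, without the silyl quench, gives the racemic hydroxy lactone F4. Acylation with vinyl acetate catalysed by Candida antarctica lipase B is expected, by the empirical size rule for secondary alcohols, to acetylate the (3S,4S,5R) enantiomer; this gives acetate F5, which is separated from the unreacted enantiomer. K2CO3 in MeOH at 0 °C gives F6, and Et3SiCl/imidazole gives 8.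

**Step 6.** C-alkylation of the hindered, fully substituted α-silyloxy enolate may be slow, allowing O-alkylation or decomposition of the labile benzylic bromide. The fallback sets out from 8 and returns at 10. It forms the C4–C7' bond by an aldol reaction and removes the extra oxygen afterwards. The lithium enolate of 8 is added to 3,4-dimethoxybenzaldehyde (a smaller, more reactive electrophile with the same anti approach) to give carbinol F7 as a mixture at the new carbinol carbon. 1,1'-Thiocarbonyldiimidazole/DMAP gives thiocarbamate F8, and Barton–McCombie deoxygenation (Bu3SnH, AIBN, toluene, 80 °C) gives 10.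

**Step 8.** The Lewis acid may open unintended ionization paths: Friedel–Crafts capture of the C5 oxocarbenium ion by the dimethoxyphenyl ring, premature loss of the triethylsilyl ether, or opening of the benzylic C2–O1 bond with loss of the C2 configuration. The fallback sets out from 10 and returns at 12, and avoids cationic intermediates. LiBH4 (THF, 0 °C) reduces the lactone to diol F9. A Mitsunobu cyclodehydration (PPh3, diisopropyl azodicarboxylate, toluene, 0 °C to rt) activates the less hindered primary hydroxyl at C5, which is displaced by the C2 hydroxyl with retention at C2 to give 12.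

## Further compounds

F1 | step 4 | methyl (Z)-4-[(tert-butyldiphenylsilyl)oxy]-3-iodobut-2-enoate | COC(=O)/C=C(\I)CO[Si](c1ccccc1)(c1ccccc1)C(C)(C)C
F2 | step 4 | 5-[3,4-bis(tosyloxy)phenyl]-4-{[(tert-butyldiphenylsilyl)oxy]methyl}furan-2(5H)-one (racemic) | O=C1C=C(CO[Si](c2ccccc2)(c2ccccc2)C(C)(C)C)C(c2ccc(OS(=O)(=O)c3ccc(C)cc3)c(OS(=O)(=O)c3ccc(C)cc3)c2)O1
F3 | step 4 | racemic cis-5-[3,4-bis(tosyloxy)phenyl]-4-{[(tert-butyldiphenylsilyl)oxy]methyl}oxolan-2-one (6 together with its enantiomer; relative configuration shown) | O=C1C[C@H](CO[Si](c2ccccc2)(c2ccccc2)C(C)(C)C)[C@H](c2ccc(OS(=O)(=O)c3ccc(C)cc3)c(OS(=O)(=O)c3ccc(C)cc3)c2)O1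
F4 | step 4 | racemic (3S*,4S*,5R*)-5-[3,4-bis(tosyloxy)phenyl]-4-{[(tert-butyldiphenylsilyl)oxy]methyl}-3-hydroxyoxolan-2-one (relative configuration shown) | O=C1[C@@H](O)[C@H](CO[Si](c2ccccc2)(c2ccccc2)C(C)(C)C)[C@H](c2ccc(OS(=O)(=O)c3ccc(C)cc3)c(OS(=O)(=O)c3ccc(C)cc3)c2)O1
F5 | step 4 | (3S,4R,5R)-5-[3,4-bis(tosyloxy)phenyl]-4-{[(tert-butyldiphenylsilyl)oxy]methyl}-2-oxooxolan-3-yl acetate | O=C1[C@@H](OC(C)=O)[C@H](CO[Si](c2ccccc2)(c2ccccc2)C(C)(C)C)[C@H](c2ccc(OS(=O)(=O)c3ccc(C)cc3)c(OS(=O)(=O)c3ccc(C)cc3)c2)O1
F6 | step 4 | (3S,4S,5R)-5-[3,4-bis(tosyloxy)phenyl]-4-{[(tert-butyldiphenylsilyl)oxy]methyl}-3-hydroxyoxolan-2-one (single enantiomer) | O=C1[C@@H](O)[C@H](CO[Si](c2ccccc2)(c2ccccc2)C(C)(C)C)[C@H](c2ccc(OS(=O)(=O)c3ccc(C)cc3)c(OS(=O)(=O)c3ccc(C)cc3)c2)O1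
F7 | step 6 | aldol adduct of 8: 3-[(3,4-dimethoxyphenyl)(hydroxy)methyl] lactone, ring configuration as in 10, carbinol carbon as a mixture | O=C1[C@@](O[Si](CC)(CC)CC)(C(O)c2ccc(OC)c(OC)c2)[C@H](CO[Si](c2ccccc2)(c2ccccc2)C(C)(C)C)[C@H](c2ccc(OS(=O)(=O)c3ccc(C)cc3)c(OS(=O)(=O)c3ccc(C)cc3)c2)O1
F8 | step 6 | O-(imidazol-1-ylthiocarbonyl) derivative of F7 | O=C1[C@@](O[Si](CC)(CC)CC)(C(OC(=S)n2ccnc2)c2ccc(OC)c(OC)c2)[C@H](CO[Si](c2ccccc2)(c2ccccc2)C(C)(C)C)[C@H](c2ccc(OS(=O)(=O)c3ccc(C)cc3)c(OS(=O)(=O)c3ccc(C)cc3)c2)O1
F9 | step 8 | 1-[3,4-bis(tosyloxy)phenyl]-2-{[(tert-butyldiphenylsilyl)oxy]methyl}-3-[(3,4-dimethoxyphenyl)methyl]-3-[(triethylsilyl)oxy]butane-1,4-diol, configuration as in 10 | Cc1ccc(cc1)S(=O)(=O)Oc1ccc(cc1OS(=O)(=O)c1ccc(C)cc1)[C@H](O)[C@@H](CO[Si](c1ccccc1)(c1ccccc1)C(C)(C)C)[C@](O[Si](CC)(CC)CC)(Cc1ccc(OC)c(OC)c1)CO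
A1 | alternative 1 | 4-[2-(3,4-dibenzyloxyphenyl)-1,3-dithian-2-yl]-3-[(3,4-dimethoxyphenyl)methyl]-3-hydroxyoxolan-2-one, hydroxyl trans to the dithianyl group | O=C1OC[C@H](C2(SCCCS2)c2ccc(OCc3ccccc3)c(OCc3ccccc3)c2)[C@]1(O)Cc1ccc(OC)c(OC)c1
A2 | alternative 1 | 1-(3,4-dibenzyloxyphenyl)-3-[(3,4-dimethoxyphenyl)methyl]-2-(hydroxymethyl)butane-1,3,4-triol, mixture at the benzylic carbinol | OC[C@H](C(O)c1ccc(OCc2ccccc2)c(OCc2ccccc2)c1)[C@@](O)(CO)Cc1ccc(OC)c(OC)c1
A3 | alternative 1 | (3R,4R,5S)-5-(3,4-dihydroxyphenyl)-3-[(3,4-dimethoxyphenyl)methyl]-4-(hydroxymethyl)oxolan-3-ol, the 2-epimer of 14 in the ring numbering used here | COc1ccc(C[C@]2(O)CO[C@H](c3ccc(O)c(O)c3)[C@H]2CO)cc1OC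
A4 | alternative 2 | furan | c1ccoc1
A5 | alternative 2 | rac-(1R,5S,6R)-6-[3,4-bis(tosyloxy)phenyl]-2,7-dioxabicyclo[3.2.0]hept-3-ene (exo adduct) | Cc1ccc(cc1)S(=O)(=O)Oc1ccc(cc1OS(=O)(=O)c1ccc(C)cc1)[C@@H]1O[C@H]2OC=C[C@@H]12
A6 | alternative 2 | (1R,4R,5R,6R)-6-[3,4-bis(tosyloxy)phenyl]-4-[(3,4-dimethoxyphenyl)methyl]-2,7-dioxabicyclo[3.2.0]heptan-4-ol | Cc1ccc(cc1)S(=O)(=O)Oc1ccc(cc1OS(=O)(=O)c1ccc(C)cc1)[C@@H]1O[C@H]2OC[C@@](O)(Cc3ccc(OC)c(OC)c3)[C@@H]12
A7 | alternative 3 | (R)-4-benzyl-3-[(2R,3R)-2-[(benzyloxy)methyl]-3-(3,4-dibenzyloxyphenyl)-3-hydroxypropanoyl]oxazolidin-2-one (syn-aldol adduct) | O=C1OC[C@@H](Cc2ccccc2)N1C(=O)[C@H](COCc1ccccc1)[C@@H](O)c1ccc(OCc2ccccc2)c(OCc2ccccc2)c1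
A8 | alternative 3 | cis-5-(3,4-dibenzyloxyphenyl)-4-[(benzyloxy)methyl]oxolan-3-one | O=C1CO[C@@H](c2ccc(OCc3ccccc3)c(OCc3ccccc3)c2)[C@H]1COCc1ccccc1
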